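## Analysis of the target

Conventions: eudesmane numbering (C1–C15) for the lactone half, β being the face of the C10 methyl; primed locants for the elemane cyclohexane (C1′ quaternary, C2′ isopropenyl-bearing, C4′ bonded to the pyran); pyran atoms O1, C2 (= C11), C3 (= C13), C4, C5, C6.

The target is two sesquiterpene-type halves joined through a 3,4-dihydro-2H-pyran. Pyran C2 is the spiro carbon C11 of a eudesman-8,12-olide (decalin rings A and B plus a γ-lactone), and pyran C5 carries C4′ of an elemane cyclohexane. There are eight stereocentres. In the lactone half the C10 methyl, H5, the C7–C11 bond and the C8–O bond all lie on the β face, so both the decalin and the lactone are cis-fused; the pyran oxygen sits on the α face of C11, the convex side next to H7 and H8. In the elemane ring the vinyl, isopropenyl and C4′ substituents are all equatorial (1′,2′-trans, 2′,4′-cis) with the methyl axial, and the absolute configuration (1′R,2′R,4′S) is the mirror image of the common β-elemene series, so the chiral pool does not supply it. The halves are linked only through the achiral pyran atoms C3–C6, so neither relays stereochemistry to the other and each must be made as a single enantiomer. Sensitive groups are the acid-labile enol ether, the vinyl, isopropenyl and exocyclic methylene groups (no hydrogenation, peracid, electrophilic halogen or strong acid late), the lactone, and C5, which can epimerise whenever C4 is a carbonyl. The strategy rests on one feature: pyran C6 is a lone oxidised CH between O1 and C5, while C3 and C4 are plain methylenes. C4–C5 can therefore be read as an alkyne between C13 and C4′, and C6 as carbon monoxide added to it under direction from the C11 oxygen.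

## Retrosynthetic reasoning

**38 ⇒ 36 ⇒ 34.** The enol ether C5=C6 is the most fragile function and is made last, by dehydration of lactol 36. Lactol 36 is the closed form of hydroxy aldehyde 35, the conjugate-reduction product of enal 34. Staying at the aldehyde level keeps C6 at the oxidation state it has in 38, and the centre formed at C5 needs no control because it becomes sp2 again.

**34 ⇒ 33 ⇒ 31 + 32 (key disconnection).** The C5–C6 bond and a temporary C4–Si bond are cut. Forward, the hydrosilyl ether 31 takes up carbon monoxide 32 under rhodium catalysis; the five-membered O–Si tether puts silicon on C4 and the formyl group on C5. This installs C6 without touching the four alkenes, and the silicon is then exchanged for hydrogen.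

**31 ⇒ 30 ⇒ 29 ⇒ 28 + 15.** The O–Si bond, then the C11–O bond, then the C11–C13 bond are cut. C11 is the α-carbon of lactone 28, so both bonds come from enolate chemistry: alkylation with propargylic bromide 15 joins the halves, and oxygenation of the resulting enolate from the convex face sets the spiro centre. The order (carbon first, oxygen second) is what places oxygen on the α face.

**15 ⇒ 14 ⇒ 13 ⇒ 10 + 12.** The C4′–C(sp) bond is cut. An aldehyde at C4′ would equilibrate only weakly towards the equatorial epimer, so the bond is made instead from the configurationally mobile zinc reagent 13 and bromoalkyne 12. That coupling settles in the equatorial position of a ring locked by three other substituents.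

**10 ⇒ 9 ⇒ 8 ⇒ 7 ⇒ 6 ⇒ 2 + 5.** The ring bonds C1′–C6′ and C2′–C3′ are cut in a Diels–Alder sense. The trans geometry of dienophile 5 becomes the 1′,2′-trans relationship, the catalyst sets the absolute configuration, and the silyloxy group of diene 2 places a carbonyl exactly at C4′. Formyl and acetyl in 6 are the precursors of vinyl and isopropenyl. Diene 2 comes from 1, dienophile 5 from 3 and 4.

**28 ⇒ 27 ⇒ 26 ⇒ 25 ⇒ 24 ⇒ 23 ⇒ 21 + 22.** The exocyclic methylene is taken back to a C4 ketone and then to a silyl-protected carbinol, the lactone C–O bond to a C8 ketone, and the C7–C11 bond to alkylation with 22. The C4 carbinol is kept as long as possible because its equatorial silyloxy group locks the cis-decalin in one chair–chair form, in which C7 alkylation and C8 reduction have predictable outcomes.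

**21 ⇒ 20 ⇒ 19 ⇒ 18 ⇒ 17 ⇒ 16.** The C10–methyl bond is cut (conjugate methylation of an octalone, which gives the cis ring fusion), the enone is traced to an anisole by Birch reduction, and the carbinol to tetralone 16 by asymmetric transfer hydrogenation. The single carbinol centre of 17 thus controls C5, and C5 controls C10.

## Alternatives that were turned down

**Alternative 1:** The cut is the C4–C5 bond of ring A. Forward, the achiral dienone A1 would be cyclised reductively by a zerovalent nickel catalyst carrying a chiral phosphine, with a silane as hydride source. The alkyne adds to one of the two enantiotopic enone β-carbons and gives octalenone A2, setting ring A, the exocyclic methylene, the cis fusion and both decalin stereocentres in one catalytic step. On the decalin this is clearly stronger than the route used here, which spends steps 11–19, a control element and an epimer separation on the same two centres. Against it, A2 has its oxygen at C7 where the lactone needs carbon at C7 and oxygen at C8, so a 1,2-transposition with two more stereocentres follows. The enantioselectivity rests wholly on the ligand differentiating two remote enone faces. The spiro pyran and the elemane half are left untouched. The chosen strategy offers in its place a direct answer to the dihydropyran: the C5–C6 bond, the correct oxidation level at C3, C4 and C6, and the union of the halves all follow from one alkyne.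

**Alternative 2:** The cut is the C1′–C2′ bond, read backwards as the [3,3] shift of a ten-membered 1,5-diene. Forward, heating the (E,E)-cyclodecadiene A3 passes through a chair transition state, forms C1′–C2′, breaks the opposite allylic bond and gives elemene A4 with the quaternary and adjacent tertiary centres trans. For C1′/C2′ this is stronger than the Diels–Alder of step 3: no catalyst-controlled face selection, full atom economy, and C4′ already equatorial. Against it, A3 is the unnatural enantiomer of a strained medium ring that rearranges on gentle warming, and its synthesis would be longer than the whole elemane branch used here. More seriously, A4 is a hydrocarbon whose C4′ isopropenyl group cannot be told apart from the one at C2′, while the target needs C4′ bonded to pyran C5. The step also contributes nothing to the pyran or the spiro centre. The chosen route gives instead a C4′ ketone (8) as a handle, so the halves are joined through C4′ without differentiating like groups.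

**Alternative 3:** The cut is the O1–C6 bond, with the furan of A5 as a masked 1,4-dicarbonyl that already holds pyran C3–C6. Forward, oxidation of the tertiary furfuryl alcohol A5 with an electrophilic bromine source in buffered aqueous solvent (or at an anode) opens the furan; the aldehyde is captured by the tertiary hydroxyl to give pyranone lactol A6. As a ring-forming step this is operationally simpler and more dependable than a carbonylation under pressure, and on that point it is stronger. Against it, A6 is over-oxidised for this target: it has a ketone at C3 next to the spiro centre and a C4=C5 double bond, where the target has two methylenes and a C5=C6 enol ether. Removing a hindered ketone, reducing the enone and shifting the double bond would cost at least four redox steps, against three simple steps after the key step here. Electrophilic bromine would also compete for the isopropenyl, vinyl and exocyclic methylene groups, and A5 needs a 2,4-disubstituted furan carrying the elemane ring. The chosen strategy keeps C3 and C4 at the methylene level throughout and sets C11 by convex-face oxygenation in step 21.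

Key step: step 23

Assumption: the (R)-prolinol-derived oxazaborolidinium catalyst of step 3 is taken to expose the face of aldehyde-bound 5 that leads to (1S,6S)-6; if the sense of induction proves opposite, the catalyst from (S)-prolinol is used and nothing else changes.

Assumption: compounds 1, 3, 4, 11, 16, 22 and 32 and all reagents are taken as commercial.

## Route

Step 1
Reactants: 1 methyl vinyl ketone (but-3-en-2-one)
Product: 2 2-(triisopropylsilyloxy)buta-1,3-diene
Conditions: i-Pr3SiOTf, Et3N, Et2O, 0 → 23 °C
Reagents that add atoms: triisopropylsilyl trifluoromethanesulfonate, CC(C)[Si](C(C)C)(C(C)C)OS(=O)(=O)C(F)(F)F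
Why: Soft enolisation of the methyl ketone and O-silylation (silyl enol ether formation) give the 2-silyloxy diene; the bulky silyl group keeps diene and cycloadduct intact under the acidic catalyst of step 3.

Step 2
Reactants: 3 methylglyoxal (2-oxopropanal, 40% in water); 4 2-(triphenylphosphoranylidene)propanal
Product: 5 (E)-2-methyl-4-oxopent-2-enal
Conditions: CH2Cl2/H2O, 23 → 40 °C, 3 in excess
Reagents that add atoms: none
Why: Wittig olefination of the formyl-stabilised ylide at the aldehyde carbon of 3, which is far more electrophilic than its ketone; stabilised ylides give the (E)-alkene, here with formyl and acetyl trans.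

Step 3
Reactants: 2 2-(triisopropylsilyloxy)buta-1,3-diene; 5 (E)-2-methyl-4-oxopent-2-enal
Product: 6 (1S,6S)-6-acetyl-1-methyl-4-(triisopropylsilyloxy)cyclohex-3-ene-1-carbaldehyde
Conditions: (R)-3,3-diphenyl-1-(2-methylphenyl)tetrahydro-1H,3H-pyrrolo[1,2-c][1,3,2]oxazaborole (15 mol %), HN(SO2CF3)2 (12 mol %), CH2Cl2, −78 → −40 °C
Reagents that add atoms: none
Why: Catalytic enantioselective Diels–Alder reaction of an α-methyl enal bound through its formyl group to the chiral oxazaborolidinium ion; the nucleophilic diene terminus bonds to the carbon β to the activated aldehyde, so the quaternary carbon ends para to the silyloxy carbon. The trans formyl/acetyl geometry of 5 is carried suprafacially into the 1,6-trans adduct, and the catalyst sets the absolute configuration.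

Step 4
Reactants: 6 (1S,6S)-6-acetyl-1-methyl-4-(triisopropylsilyloxy)cyclohex-3-ene-1-carbaldehyde
Product: 7 (4R,5R)-4-ethenyl-4-methyl-5-(prop-1-en-2-yl)-1-(triisopropylsilyloxy)cyclohex-1-ene
Conditions: Ph3PCH3Br, KN(SiMe3)2 (slight deficit to the salt), THF, −78 → 23 °C
Reagents that add atoms: methyltriphenylphosphonium bromide, C[P+](c1ccccc1)(c1ccccc1)c1ccccc1.[Br-]
Why: Double Wittig methylenation turns formyl into vinyl and acetyl into isopropenyl in one operation, the aldehyde reacting first; the ring ketone stays masked as the silyl enol ether. No free base is left over, which protects the centre α to the acetyl group from epimerisation.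

Step 5
Reactants: 7 (4R,5R)-4-ethenyl-4-methyl-5-(prop-1-en-2-yl)-1-(triisopropylsilyloxy)cyclohex-1-ene
Product: 8 (3R,4R)-4-ethenyl-4-methyl-3-(prop-1-en-2-yl)cyclohexan-1-one
Conditions: Bu4NF, AcOH, THF, 0 °C
Reagents that add atoms: none
Why: Fluoride cleavage of the silyl enol ether and protonation of the enolate (desilylation); the buffered medium avoids acid at the isopropenyl group, and neither stereocentre is α to the ketone.

Step 6
Reactants: 8 (3R,4R)-4-ethenyl-4-methyl-3-(prop-1-en-2-yl)cyclohexan-1-one
Product: 9 (1S,3R,4R)-4-ethenyl-4-methyl-3-(prop-1-en-2-yl)cyclohexan-1-ol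
Conditions: NaBH4, MeOH, 0 °C
Reagents that add atoms: none
Why: Borohydride reduction; axial hydride attack on the locked chair should give mainly the equatorial alcohol. Any axial epimer is carried along, because this centre is erased at the organozinc stage.

Step 7
Reactants: 9 (1S,3R,4R)-4-ethenyl-4-methyl-3-(prop-1-en-2-yl)cyclohexan-1-ol
Product: 10 (1R,2R,4R)-1-ethenyl-4-iodo-1-methyl-2-(prop-1-en-2-yl)cyclohexane
Conditions: I2, PPh3, imidazole, toluene, 0 → 23 °C
Reagents that add atoms: iodine, II
Why: Appel-type iodination through the alkoxyphosphonium ion with inversion, so mainly the axial iodide is expected; an equatorial leaving group also limits competing elimination.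

Step 8
Reactants: 11 tert-butyldimethyl(prop-2-yn-1-yloxy)silane
Product: 12 (3-bromoprop-2-yn-1-yloxy)(tert-butyl)dimethylsilane
Conditions: N-bromosuccinimide, AgNO3 (10 mol %), acetone, 23 °C
Reagents that add atoms: N-bromosuccinimide, O=C1CCC(=O)N1Br
Why: Silver-catalysed electrophilic bromination of the terminal alkyne through the silver acetylide.

Step 9
Reactants: 10 (1R,2R,4R)-1-ethenyl-4-iodo-1-methyl-2-(prop-1-en-2-yl)cyclohexane; 12 (3-bromoprop-2-yn-1-yloxy)(tert-butyl)dimethylsilane
Product: 14 tert-butyldimethyl({3-[(1S,3R,4R)-4-ethenyl-4-methyl-3-(prop-1-en-2-yl)cyclohexyl]prop-2-yn-1-yl}oxy)silane, via cyclohexylzinc iodide 13 (not isolated)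
Conditions: Zn, LiCl, THF, 25 °C; then 12, PdCl2[P(C6H2(OMe)3-2,4,6)3]2 (5 mol %), THF, −20 → 23 °C
Reagents that add atoms: none
Why: Zinc insertion into the C–I bond erases the configuration at that carbon; the secondary alkylzinc then couples with the bromoalkyne in a palladium-catalysed Negishi-type C(sp3)–C(sp) coupling. The ring is locked by equatorial vinyl and isopropenyl groups, and the carbon–metal bond settles in the equatorial position before reductive elimination with retention, so the alkynyl group ends cis to the isopropenyl group (1S).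

Step 10
Reactants: 14 tert-butyldimethyl({3-[(1S,3R,4R)-4-ethenyl-4-methyl-3-(prop-1-en-2-yl)cyclohexyl]prop-2-yn-1-yl}oxy)silane
Product: 15 (1R,2R,4S)-4-(3-bromoprop-1-yn-1-yl)-1-ethenyl-1-methyl-2-(prop-1-en-2-yl)cyclohexane
Conditions: Ph3PBr2, CH2Cl2, 0 → 23 °C
Reagents that add atoms: dibromotriphenylphosphorane, BrP(Br)(c1ccccc1)(c1ccccc1)c1ccccc1
Why: Direct conversion of a primary silyl ether into the bromide: the phosphorane takes the oxygen as an alkoxyphosphonium ion and bromide displaces it (SN2), with no free acid to touch the alkenes.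

Step 11
Reactants: 16 6-methoxy-1-tetralone
Product: 17 (S)-6-methoxy-1,2,3,4-tetrahydronaphthalen-1-ol
Conditions: RuCl[(S,S)-TsNCH(Ph)CH(Ph)NH2](p-cymene) (1 mol %), HCO2H/Et3N (5:2), 40 °C
Reagents that add atoms: none
Why: Noyori-type asymmetric transfer hydrogenation of an aryl ketone; the (S,S)-catalyst delivers hydride to give the (S)-carbinol, as for 1-tetralone itself.

Step 12
Reactants: 17 (S)-6-methoxy-1,2,3,4-tetrahydronaphthalen-1-ol
Product: 19 (4aS,5S)-5-hydroxy-4,4a,5,6,7,8-hexahydronaphthalen-2(3H)-one, via dihydroanisole 18 (not isolated)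
Conditions: Li, NH3 (l), t-BuOH, THF, −78 → −33 °C; then 1 M HCl, THF, 23 °C
Reagents that add atoms: water, O
Why: Birch reduction of the anisole ring (the benzylic alkoxide formed in situ resists hydrogenolysis), then enol ether hydrolysis and acid-mediated conjugation. The acid equilibrates the new ring-fusion centre through the dienol; the epimer with hydroxyl and ring bond both equatorial (OH cis to the ring-fusion hydrogen) should be favoured and is separated, the other being re-equilibrated and recycled.

Step 13
Reactants: 19 (4aS,5S)-5-hydroxy-4,4a,5,6,7,8-hexahydronaphthalen-2(3H)-one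
Product: 20 (4aS,5S)-5-(tert-butyldimethylsilyloxy)-4,4a,5,6,7,8-hexahydronaphthalen-2(3H)-one
Conditions: t-BuMe2SiCl, imidazole, DMF, 23 °C
Reagents that add atoms: tert-butyldimethylsilyl chloride, CC(C)(C)[Si](C)(C)Cl
Why: Standard silylation of the secondary alcohol; the equatorial silyloxy group later serves as the conformational anchor of the cis-decalin.

Step 14
Reactants: 20 (4aS,5S)-5-(tert-butyldimethylsilyloxy)-4,4a,5,6,7,8-hexahydronaphthalen-2(3H)-one
Product: 21 (4aS,5S,8aR)-5-(tert-butyldimethylsilyloxy)-8a-methyloctahydronaphthalen-2(1H)-one (cis-fused; eudesmane numbering: 4β-silyloxy 5β-H 10β-methyl 8-ketone)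
Conditions: Me2CuLi (from MeLi, CuI), Et2O, −30 → 0 °C; aq. NH4Cl
Reagents that add atoms: methyllithium (as lithium dimethylcuprate), [Li]C
Why: Cuprate conjugate addition to the ring-fusion β-carbon; axial attack anti to the pseudoaxial ring-A bond at C5 gives the cis-fused decalone (methyl cis to H5), the established outcome for such octalones, so C10 follows from C5.

Step 15
Reactants: 21 (4aS,5S,8aR)-5-(tert-butyldimethylsilyloxy)-8a-methyloctahydronaphthalen-2(1H)-one; 22 methyl bromoacetate
Product: 23 methyl 2-[4β-(tert-butyldimethylsilyloxy)-10β-methyl-8-oxo-5βH-decalin-7β-yl]acetate (eudesmane numbering)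
Conditions: LiN(i-Pr)2, THF, −78 °C; then 22, DMPU, −78 → −30 °C
Reagents that add atoms: none
Why: Kinetic enolate formation at C7, away from the neopentyl C9, followed by enolate alkylation. With the decalin locked by the equatorial silyloxy group (C10 methyl axial on ring B), attack anti to the axial C4 bond gives the equatorial 7β side chain, which is also the thermodynamic epimer.

Step 16
Reactants: 23 methyl 2-[4β-(tert-butyldimethylsilyloxy)-10β-methyl-8-oxo-5βH-decalin-7β-yl]acetate
Product: 25 4β-(tert-butyldimethylsilyloxy)-5βH-13,15-dinoreudesman-8β,12-olide, via hydroxy ester 24 (not isolated)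
Conditions: LiBH(s-Bu)3, THF, −78 → 23 °C; aq. NH4Cl
Reagents that add atoms: none
Why: Bulky hydride reduction; the axial path to C8 on the β face is blocked by the syn-axial C10 methyl, so hydride enters equatorially from the α face and gives the axial 8β-alkoxide. Being cis to the C7 side chain, it closes the cis-fused γ-lactone (lactonisation) on warming.

Step 17
Reactants: 25 4β-(tert-butyldimethylsilyloxy)-5βH-13,15-dinoreudesman-8β,12-olide
Product: 26 4β-hydroxy-5βH-13,15-dinoreudesman-8β,12-olide
Conditions: Bu4NF, THF, 40 °C
Reagents that add atoms: none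
Why: Fluoride desilylation; the lactone and all stereocentres are unaffected.

Step 18
Reactants: 26 4β-hydroxy-5βH-13,15-dinoreudesman-8β,12-olide
Product: 27 4-oxo-5βH-13,15-dinoreudesman-8β,12-olide
Conditions: Dess–Martin periodinane, NaHCO3, CH2Cl2, 23 °C
Reagents that add atoms: none
Why: Dess–Martin oxidation under buffered, non-enolising conditions, so the ring-fusion hydrogen α to the new ketone keeps its cis configuration.

Step 19
Reactants: 27 4-oxo-5βH-13,15-dinoreudesman-8β,12-olide
Product: 28 5βH-13-noreudesm-4(15)-en-8β,12-olide [(3aR,4aR,8aR,9aR)-8a-methyl-5-methylidene-3a,4,4a,6,7,8,9,9a-octahydro-3H-benzo[f][1]benzofuran-2-one]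
Conditions: Zn, CH2Br2, TiCl4, THF, 0 → 23 °C
Reagents that add atoms: dibromomethane, BrCBr
Why: Takai–Lombardo methylenation; the non-basic zinc–titanium methylene reagent reacts with the ketone but not the lactone and does not enolise, so C5 is not epimerised as it could be under a basic ylide.

Step 20
Reactants: 28 5βH-13-noreudesm-4(15)-en-8β,12-olide; 15 (1R,2R,4S)-4-(3-bromoprop-1-yn-1-yl)-1-ethenyl-1-methyl-2-(prop-1-en-2-yl)cyclohexane
Product: 29 11α-{3-[(1S,3R,4R)-4-ethenyl-4-methyl-3-(prop-1-en-2-yl)cyclohexyl]prop-2-yn-1-yl}-5βH-13-noreudesm-4(15)-en-8β,12-olide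
Conditions: LiN(i-Pr)2, THF, −78 °C; then 15, DMPU, −78 → −20 °C
Reagents that add atoms: none
Why: Lactone enolate alkylation (SN2 at the propargylic bromide) joins the halves; the electrophile should enter from the convex face, but the C11 configuration is irrelevant because the centre is re-enolised in step 21.

Step 21
Reactants: 29 11α-{3-[(1S,3R,4R)-4-ethenyl-4-methyl-3-(prop-1-en-2-yl)cyclohexyl]prop-2-yn-1-yl}-5βH-13-noreudesm-4(15)-en-8β,12-olide
Product: 30 11α-hydroxy-11β-{3-[(1S,3R,4R)-4-ethenyl-4-methyl-3-(prop-1-en-2-yl)cyclohexyl]prop-2-yn-1-yl}-5βH-13-noreudesm-4(15)-en-8β,12-olide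
Conditions: KN(SiMe3)2, THF, −78 °C; then 2-(phenylsulfonyl)-3-phenyloxaziridine, −78 °C; aq. NH4Cl
Reagents that add atoms: 2-(phenylsulfonyl)-3-phenyloxaziridine, O=S(=O)(c1ccccc1)N1OC1c1ccccc1
Why: Davis oxidation of the tetrasubstituted lactone enolate; oxygen is delivered to the convex α face of the cis-fused lactone (the side of H7 and H8), pushing the propargyl group β. This sets C11 with the configuration of the spiro centre of 38.

Step 22
Reactants: 30 11α-hydroxy-11β-{3-[(1S,3R,4R)-4-ethenyl-4-methyl-3-(prop-1-en-2-yl)cyclohexyl]prop-2-yn-1-yl}-5βH-13-noreudesm-4(15)-en-8β,12-olide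
Product: 31 11α-(dimethylsilyloxy)-11β-{3-[(1S,3R,4R)-4-ethenyl-4-methyl-3-(prop-1-en-2-yl)cyclohexyl]prop-2-yn-1-yl}-5βH-13-noreudesm-4(15)-en-8β,12-olide
Conditions: Me2SiHCl, Et3N, DMAP (cat.), CH2Cl2, 0 → 23 °C; used without chromatography
Reagents that add atoms: chlorodimethylsilane, C[SiH](C)Cl
Why: O-silylation of the tertiary alcohol with a small chlorosilane; this installs the Si–H tether that directs the key step.

Step 23
Reactants: 31 11α-(dimethylsilyloxy)-11β-{3-[(1S,3R,4R)-4-ethenyl-4-methyl-3-(prop-1-en-2-yl)cyclohexyl]prop-2-yn-1-yl}-5βH-13-noreudesm-4(15)-en-8β,12-olide; 32 carbon monoxide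
Product: 33 (2Z)-2-[(1S,3R,4R)-4-ethenyl-4-methyl-3-(prop-1-en-2-yl)cyclohexyl]-2-(2,2-dimethyl-1,2-oxasilolan-3-ylidene)acetaldehyde spiro-fused at oxasilolane C5 to C11 of 5βH-13-noreudesm-4(15)-en-8β,12-olide (ring oxygen 11α)
Conditions: Rh(acac)(CO)2 (2 mol %), CO (40 atm), toluene, 60 °C
Reagents that add atoms: none
Why: The Si–H bond adds oxidatively to monovalent rhodium carbonyl, the tethered silyl group is transferred to the nearer alkyne carbon (pyran C4), CO inserts into the resulting alkenyl–rhodium bond at C5, and reductive elimination of the acyl hydride releases the aldehyde and the catalyst. The closest known reaction type is the rhodium-catalysed intramolecular silylformylation of alkynyl hydrosilyl ethers, which is established for internal homopropargylic cases. One ring closes, the 1,2-oxasilolane, by 5-exo-dig attack, with the geminal substitution at C11 favouring closure. No stereocentre is formed; syn addition fixes silicon and formyl cis on the tetrasubstituted alkene. The step needs regioselectivity (formyl on the carbon bearing the cyclohexyl ring), which the five-membered tether secures by holding silicon on the proximal carbon. It also needs chemoselectivity for the alkyne over the vinyl, isopropenyl and methylene groups: without hydrogen there is no hydroformylation, the only hydride is the tethered Si–H, and CO pressure suppresses simple hydrosilylation. C11 and the lactone are not touched.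

Step 24
Reactants: 33 spiro oxasilolane enal
Product: 34 11α-hydroxy-11β-{(2E)-3-[(1S,3R,4R)-4-ethenyl-4-methyl-3-(prop-1-en-2-yl)cyclohexyl]-4-oxobut-2-en-1-yl}-5βH-13-noreudesm-4(15)-en-8β,12-olide
Conditions: Bu4NF, THF, H2O (5 equiv), 0 → 23 °C
Reagents that add atoms: none
Why: Fluoride-promoted protodesilylation of the alkenyl siloxane through a pentacoordinate silicate, with retention at carbon, so hydrogen takes the place of silicon and the (E)-enal results; the Si–O bond is cleaved as well, freeing the tertiary alcohol. The formyl group is trans to the carbinol chain, so no lactol can form yet.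

Step 25
Reactants: 34 (E)-hydroxy enal
Product: 36 6-hydroxy-5-[(1S,3R,4R)-4-ethenyl-4-methyl-3-(prop-1-en-2-yl)cyclohexyl]tetrahydro-2H-pyran spiro-fused at C2 to C11 of 5βH-13-noreudesm-4(15)-en-8β,12-olide (pyran oxygen 11α; mixture at pyran C5 and C6), via hydroxy aldehyde 35 (not isolated)
Conditions: [(Ph3P)CuH]6 (0.5 equiv), benzene, H2O (10 equiv), 23 °C
Reagents that add atoms: none
Why: Copper hydride conjugate reduction: hydride adds to the β-carbon and water protonates the copper enolate, while isolated alkenes and the lactone are inert to this reagent. The saturated aldehyde is captured at once by the tertiary hydroxyl as the six-membered lactol, which shields it from over-reduction; the mixed centres at pyran C5 and C6 do not matter because both are planarised or removed in step 26.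

Step 26
Reactants: 36 spiro lactol
Product: 38 the target: 5-[(1S,3R,4R)-4-ethenyl-4-methyl-3-(prop-1-en-2-yl)cyclohexyl]-3,4-dihydro-2H-pyran spiro-fused at C2 to C11 of 5βH-13-noreudesm-4(15)-en-8β,12-olide (pyran oxygen 11α), via anomeric mesylate 37 (not isolated)
Conditions: MeSO2Cl, Et3N, CH2Cl2, 0 → 40 °C
Reagents that add atoms: none
Why: Dehydration of a lactol through its anomeric sulfonate: ionisation to the oxocarbenium ion and loss of the only β-hydrogen (at C5) give the enol ether. The basic medium is chosen over acid catalysis to spare the enol ether and the 1,1-disubstituted alkenes.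

## Compound list

1 | methyl vinyl ketone | CC(=O)C=C | starting material
2 | 2-(triisopropylsilyloxy)buta-1,3-diene | C=CC(=C)O[Si](C(C)C)(C(C)C)C(C)C | intermediate
3 | methylglyoxal | CC(=O)C=O | starting material
4 | 2-(triphenylphosphoranylidene)propanal | CC(C=O)=P(c1ccccc1)(c1ccccc1)c1ccccc1 | starting material
5 | (E)-2-methyl-4-oxopent-2-enal | O=C/C(C)=C/C(C)=O | intermediate
6 | (1S,6S)-6-acetyl-1-methyl-4-(triisopropylsilyloxy)cyclohex-3-ene-1-carbaldehyde | O=C[C@@]1(C)CC=C(O[Si](C(C)C)(C(C)C)C(C)C)C[C@@H]1C(C)=O | intermediate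
7 | (4R,5R)-4-ethenyl-4-methyl-5-(prop-1-en-2-yl)-1-(triisopropylsilyloxy)cyclohex-1-ene | C=C[C@@]1(C)CC=C(O[Si](C(C)C)(C(C)C)C(C)C)C[C@@H]1C(=C)C | intermediate
8 | (3R,4R)-4-ethenyl-4-methyl-3-(prop-1-en-2-yl)cyclohexan-1-one | C=C[C@@]1(C)CCC(=O)C[C@@H]1C(=C)C | intermediate
9 | (1S,3R,4R)-4-ethenyl-4-methyl-3-(prop-1-en-2-yl)cyclohexan-1-ol (major, equatorial OH) | C=C[C@@]1(C)CC[C@H](O)C[C@@H]1C(=C)C | intermediate
10 | (1R,2R,4R)-1-ethenyl-4-iodo-1-methyl-2-(prop-1-en-2-yl)cyclohexane (major, axial iodide) | C=C[C@@]1(C)CC[C@@H](I)C[C@@H]1C(=C)C | intermediate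
11 | tert-butyldimethyl(prop-2-yn-1-yloxy)silane | C#CCO[Si](C)(C)C(C)(C)C | starting material
12 | (3-bromoprop-2-yn-1-yloxy)(tert-butyl)dimethylsilane | BrC#CCO[Si](C)(C)C(C)(C)C | intermediate
13 | [(3R,4R)-4-ethenyl-4-methyl-3-(prop-1-en-2-yl)cyclohexyl]zinc iodide (C–Zn epimers interconvert) | C=C[C@@]1(C)CCC([Zn]I)C[C@@H]1C(=C)C | intermediate
14 | tert-butyldimethyl({3-[(1S,3R,4R)-4-ethenyl-4-methyl-3-(prop-1-en-2-yl)cyclohexyl]prop-2-yn-1-yl}oxy)silane | C=C[C@@]1(C)CC[C@H](C#CCO[Si](C)(C)C(C)(C)C)C[C@@H]1C(=C)C | intermediate
15 | (1R,2R,4S)-4-(3-bromoprop-1-yn-1-yl)-1-ethenyl-1-methyl-2-(prop-1-en-2-yl)cyclohexane | C=C[C@@]1(C)CC[C@H](C#CCBr)C[C@@H]1C(=C)C | intermediate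
16 | 6-methoxy-1-tetralone | COc1ccc2C(=O)CCCc2c1 | starting material
17 | (S)-6-methoxy-1,2,3,4-tetrahydronaphthalen-1-ol | COc1ccc2c(c1)CCC[C@@H]2O | intermediate
18 | (S)-6-methoxy-1,2,3,4,5,8-hexahydronaphthalen-1-ol | COC1=CCC2=C(C1)CCC[C@@H]2O | intermediate
19 | (4aS,5S)-5-hydroxy-4,4a,5,6,7,8-hexahydronaphthalen-2(3H)-one | O=C1CC[C@@H]2[C@@H](O)CCCC2=C1 | intermediate
20 | (4aS,5S)-5-(tert-butyldimethylsilyloxy)-4,4a,5,6,7,8-hexahydronaphthalen-2(3H)-one | O=C1CC[C@@H]2[C@@H](O[Si](C)(C)C(C)(C)C)CCCC2=C1 | intermediate
21 | (4aS,5S,8aR)-5-(tert-butyldimethylsilyloxy)-8a-methyloctahydronaphthalen-2(1H)-one (cis-fused) | O=C1CC[C@@H]2[C@@H](O[Si](C)(C)C(C)(C)C)CCC[C@]2(C)C1 | intermediate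
22 | methyl bromoacetate | COC(=O)CBr | starting material
23 | methyl 2-[4β-(tert-butyldimethylsilyloxy)-10β-methyl-8-oxo-5βH-decalin-7β-yl]acetate | COC(=O)C[C@H]1C[C@@H]2[C@@H](O[Si](C)(C)C(C)(C)C)CCC[C@]2(C)CC1=O | intermediate
24 | methyl 2-[4β-(tert-butyldimethylsilyloxy)-8β-hydroxy-10β-methyl-5βH-decalin-7β-yl]acetate | COC(=O)C[C@H]1C[C@@H]2[C@@H](O[Si](C)(C)C(C)(C)C)CCC[C@]2(C)C[C@H]1O | intermediate
25 | 4β-(tert-butyldimethylsilyloxy)-5βH-13,15-dinoreudesman-8β,12-olide | C1C(=O)O[C@@H]2C[C@@]3(C)CCC[C@H](O[Si](C)(C)C(C)(C)C)[C@H]3C[C@@H]21 | intermediate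
26 | 4β-hydroxy-5βH-13,15-dinoreudesman-8β,12-olide | C1C(=O)O[C@@H]2C[C@@]3(C)CCC[C@H](O)[C@H]3C[C@@H]21 | intermediate
27 | 4-oxo-5βH-13,15-dinoreudesman-8β,12-olide | C1C(=O)O[C@@H]2C[C@@]3(C)CCCC(=O)[C@H]3C[C@@H]21 | intermediate
28 | 5βH-13-noreudesm-4(15)-en-8β,12-olide | C1C(=O)O[C@@H]2C[C@@]3(C)CCCC(=C)[C@H]3C[C@@H]21 | intermediate
29 | 11α-propargylated lactone (11βH) | C=C[C@@]1(C)CC[C@H](C#CC[C@H]2C(=O)O[C@@H]3C[C@@]4(C)CCCC(=C)[C@H]4C[C@@H]32)C[C@@H]1C(=C)C | intermediate
30 | 11α-hydroxy-11β-propargyl lactone | C=C[C@@]1(C)CC[C@H](C#CC[C@]2(O)C(=O)O[C@@H]3C[C@@]4(C)CCCC(=C)[C@H]4C[C@@H]32)C[C@@H]1C(=C)C | intermediate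
31 | 11α-(dimethylsilyloxy)-11β-propargyl lactone (key precursor) | C=C[C@@]1(C)CC[C@H](C#CC[C@]2(O[SiH](C)C)C(=O)O[C@@H]3C[C@@]4(C)CCCC(=C)[C@H]4C[C@@H]32)C[C@@H]1C(=C)C | intermediate
32 | carbon monoxide | [C-]#[O+] | starting material
33 | spiro oxasilolane (Z)-β-silyl enal (key product) | C=C[C@@]1(C)CC[C@H](/C(C=O)=C2\C[C@]3(O[Si]2(C)C)C(=O)O[C@@H]4C[C@@]5(C)CCCC(=C)[C@H]5C[C@@H]43)C[C@@H]1C(=C)C | intermediate
34 | 11α-hydroxy (E)-enal | C=C[C@@]1(C)CC[C@H](/C(C=O)=C\C[C@]2(O)C(=O)O[C@@H]3C[C@@]4(C)CCCC(=C)[C@H]4C[C@@H]32)C[C@@H]1C(=C)C | intermediate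
35 | 11α-hydroxy saturated aldehyde (epimers at the formyl-bearing carbon) | C=C[C@@]1(C)CC[C@H](C(C=O)CC[C@]2(O)C(=O)O[C@@H]3C[C@@]4(C)CCCC(=C)[C@H]4C[C@@H]32)C[C@@H]1C(=C)C | intermediate
36 | spiro lactol (mixture at pyran C5 and C6) | C=C[C@@]1(C)CC[C@H](C2CC[C@]3(OC2O)C(=O)O[C@@H]2C[C@@]4(C)CCCC(=C)[C@H]4C[C@@H]23)C[C@@H]1C(=C)C | intermediate
37 | anomeric methanesulfonate of 36 | C=C[C@@]1(C)CC[C@H](C2CC[C@]3(OC2OS(C)(=O)=O)C(=O)O[C@@H]2C[C@@]4(C)CCCC(=C)[C@H]4C[C@@H]23)C[C@@H]1C(=C)C | intermediate
38 | CNP0353330.1 | C=C[C@@]1(C)CC[C@H](C2=CO[C@@]3(CC2)C(=O)O[C@@H]2C[C@@]4(C)CCCC(=C)[C@H]4C[C@@H]23)C[C@@H]1C(=C)C | target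

## Step count and least certain steps

Total: 26 steps. Longest linear sequence: 16 steps (steps 11–19, then 20–26, from 6-methoxy-1-tetralone 16).

**Step 23 (key step).** The most likely failures are plain intramolecular hydrosilylation without CO uptake, slow CO insertion at the alkyne carbon that carries the secondary cyclohexyl group, and isomerisation or hydrosilylation of the terminal alkenes by a rhodium hydride. The fallback replaces the alkyne carbonylation by an inverse-demand hetero-Diels–Alder union. It sets out from lactone 28 and from the zinc reagent 13 (made from 10 as in step 9) and returns at 38. Lactone 28 is aminomethylated through its lithium enolate with dimethyl(methylidene)ammonium iodide to the Mannich base F1, which is N-methylated and eliminated with NaHCO3 to the α-methylene lactone F2. Zinc reagent 13 is coupled under the palladium conditions of step 9 with commercial 2-bromo-3,3-diethoxyprop-1-ene F3 to the acetal F4, and mild aqueous acid frees the 2-substituted acrolein F5. Heating F2 with F5 in toluene with a radical inhibitor should add the enal as heterodiene across the exocyclic alkene, oxygen bonding to C11 from the convex face, to give 38 directly.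

**Step 3.** Competing coordination of the catalyst to the acetyl oxygen of 5 could erode face selectivity or regiocontrol. The fallback uses an ester in place of the ketone; it sets out from diene 2 and returns at 7. Commercial ethyl (E)-3-methyl-4-oxobut-2-enoate F6, whose ester binds the catalyst only weakly, is used as dienophile under the same catalyst to give the formyl ester F7. Wittig methylenation of the aldehyde gives the vinyl ester F8, excess MeLi gives the tertiary alcohol F9, and Burgess dehydration (syn elimination towards the unhindered methyl hydrogens) gives 7.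

**Step 9.** Incomplete equatorial control at the cyclohexyl carbon, or β-hydride elimination of the secondary alkylpalladium intermediate, would lower yield and diastereomeric purity. The fallback builds the alkyne by homologation; it sets out from ketone 8 and returns at 15. Wittig reaction with (methoxymethyl)triphenylphosphonium chloride and KN(SiMe3)2 gives the enol ether F10, and acid hydrolysis followed by K2CO3/MeOH equilibration gives the equatorial aldehyde F11, the axial epimer being separated and re-equilibrated. The Ohira–Bestmann reaction gives the terminal alkyne F12, n-BuLi and paraformaldehyde give the propargylic alcohol F13, and CBr4/PPh3 gives 15.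

**Step 24.** The basic fluoride could isomerise the enal (E/Z or into deconjugation) or cause aldol-type loss before protodesilylation is complete. The fallback takes the aldehyde out of play during desilylation; it sets out from 33 and returns at 34. Luche reduction (NaBH4, CeCl3) gives the allylic alcohol F14, the same fluoride treatment gives the diol F15, and MnO2 oxidises only the primary allylic alcohol back to enal 34.

## Further compounds

F1 | step 23 | 11α-(dimethylaminomethyl)-5βH-13-noreudesm-4(15)-en-8β,12-olide | CN(C)C[C@H]1C(=O)O[C@@H]2C[C@@]3(C)CCCC(=C)[C@H]3C[C@@H]21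
F2 | step 23 | 5βH-eudesma-4(15),11(13)-dien-8β,12-olide | C=C1C(=O)O[C@@H]2C[C@@]3(C)CCCC(=C)[C@H]3C[C@@H]21
F3 | step 23 | 2-bromo-3,3-diethoxyprop-1-ene | C=C(Br)C(OCC)OCC
F4 | step 23 | (1R,2R,4S)-4-(3,3-diethoxyprop-1-en-2-yl)-1-ethenyl-1-methyl-2-(prop-1-en-2-yl)cyclohexane | C=C[C@@]1(C)CC[C@H](C(=C)C(OCC)OCC)C[C@@H]1C(=C)C
F5 | step 23 | 2-[(1S,3R,4R)-4-ethenyl-4-methyl-3-(prop-1-en-2-yl)cyclohexyl]prop-2-enal | C=C[C@@]1(C)CC[C@H](C(=C)C=O)C[C@@H]1C(=C)C
F6 | step 3 | ethyl (E)-3-methyl-4-oxobut-2-enoate | O=C/C(C)=C/C(=O)OCC
F7 | step 3 | ethyl (1S,6S)-6-formyl-6-methyl-3-(triisopropylsilyloxy)cyclohex-3-ene-1-carboxylate | O=C[C@@]1(C)CC=C(O[Si](C(C)C)(C(C)C)C(C)C)C[C@@H]1C(=O)OCC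
F8 | step 3 | ethyl (1S,6R)-6-ethenyl-6-methyl-3-(triisopropylsilyloxy)cyclohex-3-ene-1-carboxylate | C=C[C@@]1(C)CC=C(O[Si](C(C)C)(C(C)C)C(C)C)C[C@@H]1C(=O)OCC
F9 | step 3 | 2-[(1S,6R)-6-ethenyl-6-methyl-3-(triisopropylsilyloxy)cyclohex-3-en-1-yl]propan-2-ol | C=C[C@@]1(C)CC=C(O[Si](C(C)C)(C(C)C)C(C)C)C[C@@H]1C(C)(C)O
F10 | step 9 | (1R,2R)-1-ethenyl-4-(methoxymethylidene)-1-methyl-2-(prop-1-en-2-yl)cyclohexane (E/Z mixture) | C=C[C@@]1(C)CCC(=COC)C[C@@H]1C(=C)C
F11 | step 9 | (1S,3R,4R)-4-ethenyl-4-methyl-3-(prop-1-en-2-yl)cyclohexane-1-carbaldehyde | C=C[C@@]1(C)CC[C@H](C=O)C[C@@H]1C(=C)C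
F12 | step 9 | (1R,2R,4S)-1-ethenyl-4-ethynyl-1-methyl-2-(prop-1-en-2-yl)cyclohexane | C=C[C@@]1(C)CC[C@H](C#C)C[C@@H]1C(=C)C
F13 | step 9 | 3-[(1S,3R,4R)-4-ethenyl-4-methyl-3-(prop-1-en-2-yl)cyclohexyl]prop-2-yn-1-ol | C=C[C@@]1(C)CC[C@H](C#CCO)C[C@@H]1C(=C)C
F14 | step 24 | spiro oxasilolane allylic alcohol (aldehyde of 33 reduced) | C=C[C@@]1(C)CC[C@H](/C(CO)=C2\C[C@]3(O[Si]2(C)C)C(=O)O[C@@H]4C[C@@]5(C)CCCC(=C)[C@H]5C[C@@H]43)C[C@@H]1C(=C)C
F15 | step 24 | 11α-hydroxy (E)-allylic alcohol (diol) | C=C[C@@]1(C)CC[C@H](/C(CO)=C\C[C@]2(O)C(=O)O[C@@H]3C[C@@]4(C)CCCC(=C)[C@H]4C[C@@H]32)C[C@@H]1C(=C)C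
A1 | alternative 1 | 4-methyl-4-(pent-4-yn-1-yl)cyclohexa-2,5-dien-1-one | C#CCCCC1(C)C=CC(=O)C=C1
A2 | alternative 1 | (4aR,8aR)-4a-methyl-8-methylidene-4a,5,6,7,8,8a-hexahydronaphthalen-2(1H)-one | O=C1C=C[C@@]2(C)CCCC(=C)[C@H]2C1
A3 | alternative 2 | (1E,5E,8S)-1,5-dimethyl-8-(prop-1-en-2-yl)cyclodeca-1,5-diene (enantiomeric germacrene A) | C/C1=C\CC/C(C)=C/C[C@@H](C(C)=C)CC1
A4 | alternative 2 | (1R,2R,4S)-β-elemene | C=C[C@@]1(C)CC[C@H](C(C)=C)C[C@@H]1C(=C)C
A5 | alternative 3 | 11α-hydroxy-11β-{4-[(1S,3R,4R)-4-ethenyl-4-methyl-3-(prop-1-en-2-yl)cyclohexyl]furan-2-yl}-5βH-13-noreudesm-4(15)-en-8β,12-olide | C=C[C@@]1(C)CC[C@H](c2coc(c2)[C@]3(O)C(=O)O[C@@H]4C[C@@]5(C)CCCC(=C)[C@H]5C[C@@H]43)C[C@@H]1C(=C)C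
A6 | alternative 3 | spiro 6-hydroxy-2H-pyran-3(6H)-one (anomeric mixture) | C=C[C@@]1(C)CC[C@H](C2=CC(=O)[C@]3(OC2O)C(=O)O[C@@H]4C[C@@]5(C)CCCC(=C)[C@H]5C[C@@H]43)C[C@@H]1C(=C)C
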